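The chroman ring is disconnected at C4–C4a and O1–C2, which leads back to an aryl 1,1-dimethylpropargyl ether. In the chroman benzene ring O1 lies para to C6, the carbon that carries the carbinol side chain, so the two ring carbons ortho to O1 are equivalent. One thermal operation ([3,3] shift, 1,5-hydrogen shift, oxa-6π electrocyclisation) should therefore convert the ether into a single 2H-chromene. The precursor is the complete β-oxygenated dihydrochalcone skeleton with both stereocentres in place, the carbinol and the ketone-flanking phenol masked as TBS ethers, and the propargyl ether on the para-substituted ring.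

Key step: step 9

Assumption: the (S,S) antipode of the bisphosphoramide in step 7 is taken to expose the Si face of the bound aldehyde (the face that leads to the (S)-carbinol); this is to be checked by Mosher ester analysis on a model aldol with acetophenone trimethylsilyl enol ether, and the (R,R) antipode is used if the sense proves opposite.

Step 1
Reactants: 1 4-hydroxybenzaldehyde; 2 3-chloro-3-methylbut-1-yne
Product: 3 4-(2-methylbut-3-yn-2-yloxy)benzaldehyde
Conditions: DBU, CuCl2·2H2O (cat.), MeCN, 0 °C to rt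
Reagents that add atoms: none
Why: Copper-catalysed O-propargylation (Williamson-type etherification through a copper acetylide-derived tertiary propargyl electrophile) should work well because the phenol is acidic and its electron-poor ring disfavours C-alkylation.

Step 2
Reactants: 4 2,4-dihydroxyacetophenone; 5 2-methylbut-3-en-2-ol
Product: 6 1-[2,4-dihydroxy-5-(3-methylbut-2-en-1-yl)phenyl]ethanone
Conditions: BF3·OEt2 (0.3 equiv), 1,4-dioxane, rt; chromatography
Reagents that add atoms: none
Why: Friedel–Crafts alkylation: BF3 ionises the tertiary allylic alcohol to the dimethylallyl cation, which should attack through its primary terminus at C5 (para to the 2-OH, ortho to the 4-OH, the less hindered activated position), the C3 isomer and doubly prenylated material being expected as minor products that are separated.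

Step 3
Reactants: 6 1-[2,4-dihydroxy-5-(3-methylbut-2-en-1-yl)phenyl]ethanone
Product: 7 1-[2,4-bis(tert-butyldimethylsilyloxy)-5-(3-methylbut-2-en-1-yl)phenyl]ethanone
Conditions: TBSCl (2.5 equiv), imidazole, DMF, rt
Reagents that add atoms: tert-butyldimethylsilyl chloride, CC(C)(C)[Si](C)(C)Cl
Why: Silyl ether formation on both phenols (the hydrogen-bonded 2-OH reacts more slowly but is driven by excess reagent) removes any free phenol or phenoxide that could be oxidised in the next step.

Step 4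
Reactants: 7 1-[2,4-bis(tert-butyldimethylsilyloxy)-5-(3-methylbut-2-en-1-yl)phenyl]ethanone
Product: 8 1-[2,4-bis(tert-butyldimethylsilyloxy)-5-{[(2R)-3,3-dimethyloxiran-2-yl]methyl}phenyl]ethanone
Conditions: 1,2:4,5-di-O-isopropylidene-β-D-erythro-2,3-hexodiulo-2,6-pyranose (D-fructose-derived ketone, 0.3 equiv), KHSO5 (as Oxone), K2CO3, Bu4NHSO4 (cat.), MeCN–CH2(OMe)2–aq. Na2B4O7 buffer, 0 °C
Reagents that add atoms: potassium peroxymonosulfate KHSO5, [K+].[O-]S(=O)(=O)OO
Why: Shi epoxidation: the chiral dioxirane formed from the D-fructose-derived ketone should transfer oxygen to the trisubstituted prenyl alkene through a spiro transition state, which for an ArCH2CH=CMe2 unit gives the (2R)-epoxide, while the aryl silyl ethers are expected to survive the cold buffered medium.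

Step 5
Reactants: 8 1-[2,4-bis(tert-butyldimethylsilyloxy)-5-{[(2R)-3,3-dimethyloxiran-2-yl]methyl}phenyl]ethanone
Product: 10 1-[(2S)-6-hydroxy-2-(2-hydroxypropan-2-yl)-2,3-dihydro-1-benzofuran-5-yl]ethanone, via epoxy phenoxide 9 (not isolated)
Conditions: Bu4NF (2.5 equiv), THF, 0 °C to rt; recrystallisation
Reagents that add atoms: none
Why: Fluoride cleaves both aryl silyl ethers and the phenoxide at C4 should open the epoxide by 5-exo-tet SN2 attack at the secondary carbon with inversion, which converts the (R)-epoxide into the (S)-configured C2 of the dihydrobenzofuran and releases the tertiary alcohol.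

Step 6
Reactants: 10 1-[(2S)-6-hydroxy-2-(2-hydroxypropan-2-yl)-2,3-dihydro-1-benzofuran-5-yl]ethanone
Product: 11 trimethyl({1-[(2S)-6-(trimethylsilyloxy)-2-[2-(trimethylsilyloxy)propan-2-yl]-2,3-dihydro-1-benzofuran-5-yl]ethenyl}oxy)silane
Conditions: TMSOTf (3.5 equiv), Et3N, CH2Cl2, 0 °C; non-aqueous work-up, used crude
Reagents that add atoms: trimethylsilyl trifluoromethanesulfonate, C[Si](C)(C)OS(=O)(=O)C(F)(F)F
Why: Soft enolisation and silylation: TMSOTf with Et3N should silylate the phenol and the tertiary alcohol and convert the methyl ketone, which has a single enolisable site, into its trimethylsilyl enol ether.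

Step 7
Reactants: 11 trimethyl({1-[(2S)-6-(trimethylsilyloxy)-2-[2-(trimethylsilyloxy)propan-2-yl]-2,3-dihydro-1-benzofuran-5-yl]ethenyl}oxy)silane; 3 4-(2-methylbut-3-yn-2-yloxy)benzaldehyde
Product: 13 (3S)-3-hydroxy-1-[(2S)-6-hydroxy-2-(2-hydroxypropan-2-yl)-2,3-dihydro-1-benzofuran-5-yl]-3-[4-(2-methylbut-3-yn-2-yloxy)phenyl]propan-1-one, via trichlorosilyl aldolate 12 (not isolated)
Conditions: SiCl4 (1.5 equiv), (S,S)-bisphosphoramide (two N,N'-dimethyl-1,1'-binaphthyl-2,2'-diamine-derived cyclic phosphoramide units joined by a pentane-1,5-diylbis(methylamino) tether, 5 mol %), i-Pr2NEt (10 mol %), CH2Cl2, −78 °C; aq. NaHCO3; then citric acid (cat.), MeOH, rt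
Reagents that add atoms: none
Why: Lewis-base-catalysed Mukaiyama aldol addition: the chiral bisphosphoramide ionises SiCl4 to a cationic chlorosilyl Lewis acid that binds the aromatic aldehyde, and the enoxysilane should add through an open transition state to the exposed Si face, so the (S)-carbinol centre is set by the catalyst independently of the remote dihydrobenzofuran centre; the work-up hydrolyses the silyl aldolate and both trimethylsilyl ethers.

Step 8
Reactants: 13 (3S)-3-hydroxy-1-[(2S)-6-hydroxy-2-(2-hydroxypropan-2-yl)-2,3-dihydro-1-benzofuran-5-yl]-3-[4-(2-methylbut-3-yn-2-yloxy)phenyl]propan-1-one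
Product: 14 (3S)-3-(tert-butyldimethylsilyloxy)-1-[(2S)-6-(tert-butyldimethylsilyloxy)-2-(2-hydroxypropan-2-yl)-2,3-dihydro-1-benzofuran-5-yl]-3-[4-(2-methylbut-3-yn-2-yloxy)phenyl]propan-1-one
Conditions: TBSCl (3 equiv), imidazole, DMAP (cat.), DMF, rt
Reagents that add atoms: tert-butyldimethylsilyl chloride, CC(C)(C)[Si](C)(C)Cl
Why: Silyl ether formation: TBSCl with imidazole should silylate the secondary benzylic alcohol and the phenol while the tertiary alcohol is too hindered to react, so no acidic OH remains next to the β-oxygenated ketone in the thermal step.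

Step 9
Reactants: 14 (3S)-3-(tert-butyldimethylsilyloxy)-1-[(2S)-6-(tert-butyldimethylsilyloxy)-2-(2-hydroxypropan-2-yl)-2,3-dihydro-1-benzofuran-5-yl]-3-[4-(2-methylbut-3-yn-2-yloxy)phenyl]propan-1-one
Product: 18 (3S)-3-(tert-butyldimethylsilyloxy)-1-[(2S)-6-(tert-butyldimethylsilyloxy)-2-(2-hydroxypropan-2-yl)-2,3-dihydro-1-benzofuran-5-yl]-3-(2,2-dimethyl-2H-chromen-6-yl)propan-1-one, via allenyl dienone 15 (not isolated), via allenyl phenol 16 (not isolated), via quinone methide 17 (not isolated)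
Conditions: o-xylene (degassed, dilute), BHT (cat.), 140 °C
Reagents that add atoms: none
Why: Heating should trigger an aromatic propargyl Claisen [3,3] shift of the aryl 1,1-dimethylpropargyl ether to the 6-allenylcyclohexadienone 15 (C4–C4a bond), which enolises to the ortho-allenyl phenol 16; a 1,5-hydrogen shift from the phenolic OH to the central allene carbon then gives the ortho-quinone methide 17, which closes by a thermally allowed disrotatory oxa-6π electrocyclisation (O1–C2 bond) to the 2H-chromene. The closest known reaction type is the thermal conversion of aryl 1,1-dimethylpropargyl ethers into 2,2-dimethyl-2H-chromenes. The pyran ring is therefore closed in a 6π-electrocyclic mode after the sigmatropic step has made the carbon–carbon bond, and no stereocentre is created. The only selectivity needed is regiochemical, and the substrate secures it: the ether oxygen is para to the side chain, so both ortho carbons are equivalent and the para position is blocked. The geminal methyl groups lower the temperature of the [3,3] step, and the neutral, base-free medium with the neighbouring OH groups silylated should leave the β-silyloxy ketone, the tertiary alcohol and both stereocentres untouched.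

Step 10
Reactants: 18 (3S)-3-(tert-butyldimethylsilyloxy)-1-[(2S)-6-(tert-butyldimethylsilyloxy)-2-(2-hydroxypropan-2-yl)-2,3-dihydro-1-benzofuran-5-yl]-3-(2,2-dimethyl-2H-chromen-6-yl)propan-1-one
Product: 19 (3S)-3-(tert-butyldimethylsilyloxy)-1-[(2S)-6-(tert-butyldimethylsilyloxy)-2-(2-hydroxypropan-2-yl)-2,3-dihydro-1-benzofuran-5-yl]-3-(2,2-dimethyl-3,4-dihydro-2H-chromen-6-yl)propan-1-one
Conditions: H2 (1 atm), Pd/C, Ph2S (cat.), EtOAc, rt
Reagents that add atoms: none
Why: Heterogeneous catalytic hydrogenation over sulfide-poisoned Pd/C should saturate the cis-disubstituted styrenic C3=C4 bond without hydrogenolysis of the benzylic C–O bond or reduction of the aryl ketone.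

Step 11
Reactants: 19 (3S)-3-(tert-butyldimethylsilyloxy)-1-[(2S)-6-(tert-butyldimethylsilyloxy)-2-(2-hydroxypropan-2-yl)-2,3-dihydro-1-benzofuran-5-yl]-3-(2,2-dimethyl-3,4-dihydro-2H-chromen-6-yl)propan-1-one
Product: 20 (3S)-3-(2,2-dimethyl-3,4-dihydro-2H-chromen-6-yl)-3-hydroxy-1-[(2S)-6-hydroxy-2-(2-hydroxypropan-2-yl)-2,3-dihydro-1-benzofuran-5-yl]propan-1-one
Conditions: HF·pyridine, pyridine, THF, 0 °C to rt
Reagents that add atoms: none
Why: Fluoride-mediated desilylation under pyridine-buffered, non-basic conditions should cleave the aryl and the secondary silyl ether without retro-aldol cleavage or β-elimination of the β-hydroxy ketone.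

Compound list
1 | 4-hydroxybenzaldehyde | O=Cc1ccc(O)cc1 | starting material
2 | 3-chloro-3-methylbut-1-yne | CC(C)(Cl)C#C | starting material
3 | 4-(2-methylbut-3-yn-2-yloxy)benzaldehyde | CC(C)(C#C)Oc1ccc(C=O)cc1 | intermediate
4 | 2,4-dihydroxyacetophenone | CC(=O)c1ccc(O)cc1O | starting material
5 | 2-methylbut-3-en-2-ol | CC(C)(O)C=C | starting material
6 | 1-[2,4-dihydroxy-5-(3-methylbut-2-en-1-yl)phenyl]ethanone | CC(=O)c1cc(CC=C(C)C)c(O)cc1O | intermediate
7 | 1-[2,4-bis(tert-butyldimethylsilyloxy)-5-(3-methylbut-2-en-1-yl)phenyl]ethanone | CC(=O)c1cc(CC=C(C)C)c(O[Si](C)(C)C(C)(C)C)cc1O[Si](C)(C)C(C)(C)C | intermediate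
8 | 1-[2,4-bis(tert-butyldimethylsilyloxy)-5-{[(2R)-3,3-dimethyloxiran-2-yl]methyl}phenyl]ethanone | CC(=O)c1cc(C[C@H]2OC2(C)C)c(O[Si](C)(C)C(C)(C)C)cc1O[Si](C)(C)C(C)(C)C | intermediate
9 | 1-[5-{[(2R)-3,3-dimethyloxiran-2-yl]methyl}-2,4-dihydroxyphenyl]ethanone, present as its phenoxide | CC(=O)c1cc(C[C@H]2OC2(C)C)c(O)cc1O | intermediate
10 | 1-[(2S)-6-hydroxy-2-(2-hydroxypropan-2-yl)-2,3-dihydro-1-benzofuran-5-yl]ethanone | CC(=O)c1cc2c(cc1O)O[C@H](C(C)(C)O)C2 | intermediate
11 | trimethyl({1-[(2S)-6-(trimethylsilyloxy)-2-[2-(trimethylsilyloxy)propan-2-yl]-2,3-dihydro-1-benzofuran-5-yl]ethenyl}oxy)silane | C=C(O[Si](C)(C)C)c1cc2c(cc1O[Si](C)(C)C)O[C@H](C(C)(C)O[Si](C)(C)C)C2 | intermediate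
12 | trichlorosilyl ether of the (3S)-aldol adduct, with the phenol and the tertiary alcohol still as trimethylsilyl ethers | CC(C)(C#C)Oc1ccc([C@@H](O[Si](Cl)(Cl)Cl)CC(=O)c2cc3c(cc2O[Si](C)(C)C)O[C@H](C(C)(C)O[Si](C)(C)C)C3)cc1 | intermediate
13 | (3S)-3-hydroxy-1-[(2S)-6-hydroxy-2-(2-hydroxypropan-2-yl)-2,3-dihydro-1-benzofuran-5-yl]-3-[4-(2-methylbut-3-yn-2-yloxy)phenyl]propan-1-one | CC(C)(C#C)Oc1ccc([C@@H](O)CC(=O)c2cc3c(cc2O)O[C@H](C(C)(C)O)C3)cc1 | intermediate
14 | (3S)-3-(tert-butyldimethylsilyloxy)-1-[(2S)-6-(tert-butyldimethylsilyloxy)-2-(2-hydroxypropan-2-yl)-2,3-dihydro-1-benzofuran-5-yl]-3-[4-(2-methylbut-3-yn-2-yloxy)phenyl]propan-1-one | CC(C)(C#C)Oc1ccc([C@@H](O[Si](C)(C)C(C)(C)C)CC(=O)c2cc3c(cc2O[Si](C)(C)C(C)(C)C)O[C@H](C(C)(C)O)C3)cc1 | intermediate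
15 | 6-(3-methylbuta-1,2-dien-1-yl)cyclohexa-2,4-dien-1-one carrying the silylated side chain at C4 (epimers at C6) | CC(C)=C=CC1C=C([C@@H](O[Si](C)(C)C(C)(C)C)CC(=O)c2cc3c(cc2O[Si](C)(C)C(C)(C)C)O[C@H](C(C)(C)O)C3)C=CC1=O | intermediate
16 | 2-(3-methylbuta-1,2-dien-1-yl)phenol carrying the silylated side chain at C4 | CC(C)=C=Cc1cc([C@@H](O[Si](C)(C)C(C)(C)C)CC(=O)c2cc3c(cc2O[Si](C)(C)C(C)(C)C)O[C@H](C(C)(C)O)C3)ccc1O | intermediate
17 | 6-(3-methylbut-2-en-1-ylidene)cyclohexa-2,4-dien-1-one (ortho-quinone methide) carrying the silylated side chain at C4 | CC(C)=CC=C1C=C([C@@H](O[Si](C)(C)C(C)(C)C)CC(=O)c2cc3c(cc2O[Si](C)(C)C(C)(C)C)O[C@H](C(C)(C)O)C3)C=CC1=O | intermediate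
18 | (3S)-3-(tert-butyldimethylsilyloxy)-1-[(2S)-6-(tert-butyldimethylsilyloxy)-2-(2-hydroxypropan-2-yl)-2,3-dihydro-1-benzofuran-5-yl]-3-(2,2-dimethyl-2H-chromen-6-yl)propan-1-one | CC1(C)C=Cc2cc([C@@H](O[Si](C)(C)C(C)(C)C)CC(=O)c3cc4c(cc3O[Si](C)(C)C(C)(C)C)O[C@H](C(C)(C)O)C4)ccc2O1 | intermediate
19 | (3S)-3-(tert-butyldimethylsilyloxy)-1-[(2S)-6-(tert-butyldimethylsilyloxy)-2-(2-hydroxypropan-2-yl)-2,3-dihydro-1-benzofuran-5-yl]-3-(2,2-dimethyl-3,4-dihydro-2H-chromen-6-yl)propan-1-one | CC1(C)CCc2cc([C@@H](O[Si](C)(C)C(C)(C)C)CC(=O)c3cc4c(cc3O[Si](C)(C)C(C)(C)C)O[C@H](C(C)(C)O)C4)ccc2O1 | intermediate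
20 | (3S)-3-(2,2-dimethyl-3,4-dihydro-2H-chromen-6-yl)-3-hydroxy-1-[(2S)-6-hydroxy-2-(2-hydroxypropan-2-yl)-2,3-dihydro-1-benzofuran-5-yl]propan-1-one | CC1(C)CCc2cc([C@@H](O)CC(=O)c3cc4c(cc3O)O[C@H](C(C)(C)O)C4)ccc2O1 | target

Total step count: 11. Longest linear sequence: 10 steps (steps 2 to 11, from 4); aldehyde 3 is made in one step and joins at step 7.

Steps most likely to fail

1. Step 7. Facial discrimination at the aldehyde may be incomplete, which would give the carbinol epimer as a diastereomer that is hard to remove because the second stereocentre is remote. Turnover may also be slow with the ortho-silyloxy enoxysilane, and the electron-rich benzylic silyl aldolate may ionise. The fallback sets out from 10 and 3 and comes back at 13. Ketone 10 is O-allylated at the hydrogen-bonded phenol (allyl bromide, K2CO3, DMF) to give 1-[(2S)-2-(2-hydroxypropan-2-yl)-6-(prop-2-en-1-yloxy)-2,3-dihydro-1-benzofuran-5-yl]ethanone F1. Claisen–Schmidt condensation with 3 (KOH, EtOH) should give (2E)-1-[(2S)-2-(2-hydroxypropan-2-yl)-6-(prop-2-en-1-yloxy)-2,3-dihydro-1-benzofuran-5-yl]-3-[4-(2-methylbut-3-yn-2-yloxy)phenyl]prop-2-en-1-one F2. Juliá–Colonna epoxidation with poly-D-leucine (urea–H2O2, DBU, THF) is expected to give [(2S,3R)-3-[4-(2-methylbut-3-yn-2-yloxy)phenyl]oxiran-2-yl][(2S)-2-(2-hydroxypropan-2-yl)-6-(prop-2-en-1-yloxy)-2,3-dihydro-1-benzofuran-5-yl]methanone F3, which may be purified by crystallisation. Reductive opening of the Cα–O bond with the phenylselenide reagent from PhSeSePh and NaBH4 (AcOH, EtOH, 0 °C) should give (3S)-3-hydroxy-1-[(2S)-2-(2-hydroxypropan-2-yl)-6-(prop-2-en-1-yloxy)-2,3-dihydro-1-benzofuran-5-yl]-3-[4-(2-methylbut-3-yn-2-yloxy)phenyl]propan-1-one F4. Removal of the allyl group with Pd(PPh3)4 (cat.) and morpholine in THF returns 13.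

2. Step 2. Alkylation may occur at C3 instead of C5 or twice, and the acid may close the ortho-prenyl phenol to a chroman, so that little 6 is obtained. The fallback sets out from 4 and comes back at 7. Compound 4 is brominated para to the 2-OH (NBS, MeCN, 0 °C) to give 1-(5-bromo-2,4-dihydroxyphenyl)ethanone F5. Silylation of both phenols (TBSCl, imidazole, DMF) gives 1-[5-bromo-2,4-bis(tert-butyldimethylsilyloxy)phenyl]ethanone F6. Stille coupling with tributyl(3-methylbut-2-en-1-yl)stannane (Pd(PPh3)4, DMF, 90 °C), in which reductive elimination at the less hindered terminus of the prenyl–palladium intermediate should deliver the linear prenyl group, gives 7.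

3. Step 9. At the temperature required, silanol may be lost from the β-silyloxy ketone to give the enone, or the quinone methide may be trapped intermolecularly. The fallback sets out from 3 and comes back at 20, and it moves the same pericyclic cascade ahead of the aldol. Aldehyde 3 alone is heated (o-xylene, 140 °C) to give 2,2-dimethyl-2H-chromene-6-carbaldehyde F7. Hydrogenation (H2, Pd/C, Ph2S, EtOAc) gives 2,2-dimethyl-3,4-dihydro-2H-chromene-6-carbaldehyde F8. The aldol of step 7 between F8 and 11 with the same catalyst, followed by the same hydrolytic work-up, should give 20 directly, so steps 8 to 11 are not needed.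

Further compounds
F1 | step 7 | 1-[(2S)-2-(2-hydroxypropan-2-yl)-6-(prop-2-en-1-yloxy)-2,3-dihydro-1-benzofuran-5-yl]ethanone | CC(=O)c1cc2c(cc1OCC=C)O[C@H](C(C)(C)O)C2
F2 | step 7 | (2E)-1-[(2S)-2-(2-hydroxypropan-2-yl)-6-(prop-2-en-1-yloxy)-2,3-dihydro-1-benzofuran-5-yl]-3-[4-(2-methylbut-3-yn-2-yloxy)phenyl]prop-2-en-1-one | CC(C)(C#C)Oc1ccc(/C=C/C(=O)c2cc3c(cc2OCC=C)O[C@H](C(C)(C)O)C3)cc1
F3 | step 7 | [(2S,3R)-3-[4-(2-methylbut-3-yn-2-yloxy)phenyl]oxiran-2-yl][(2S)-2-(2-hydroxypropan-2-yl)-6-(prop-2-en-1-yloxy)-2,3-dihydro-1-benzofuran-5-yl]methanone | CC(C)(C#C)Oc1ccc([C@H]2O[C@@H]2C(=O)c3cc4c(cc3OCC=C)O[C@H](C(C)(C)O)C4)cc1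
F4 | step 7 | (3S)-3-hydroxy-1-[(2S)-2-(2-hydroxypropan-2-yl)-6-(prop-2-en-1-yloxy)-2,3-dihydro-1-benzofuran-5-yl]-3-[4-(2-methylbut-3-yn-2-yloxy)phenyl]propan-1-one | CC(C)(C#C)Oc1ccc([C@@H](O)CC(=O)c2cc3c(cc2OCC=C)O[C@H](C(C)(C)O)C3)cc1
F5 | step 2 | 1-(5-bromo-2,4-dihydroxyphenyl)ethanone | CC(=O)c1cc(Br)c(O)cc1O
F6 | step 2 | 1-[5-bromo-2,4-bis(tert-butyldimethylsilyloxy)phenyl]ethanone | CC(=O)c1cc(Br)c(O[Si](C)(C)C(C)(C)C)cc1O[Si](C)(C)C(C)(C)C
F7 | step 9 | 2,2-dimethyl-2H-chromene-6-carbaldehyde | CC1(C)C=Cc2cc(C=O)ccc2O1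
F8 | step 9 | 2,2-dimethyl-3,4-dihydro-2H-chromene-6-carbaldehyde | CC1(C)CCc2cc(C=O)ccc2O1
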